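(The runs are simulated for an exercise, and the scatter is random.)

Count the reagent against the starting material before you look at the catalyst.

common to all: reagent 0.429 M
- Saturday's: starting material 0.39 M; free catalyst 5.8 mM; run made earlier
- Friday's: starting material 0.39 M; free catalyst 8.5 mM; run made earlier
- Thursday's: starting material 0.84 M; free catalyst 6.6 mM; run made earlier
- north-west: starting material 0.39 M; free catalyst 6.6 mM; time 6.0 min
- north-east: starting material 1.2 M; free catalyst 10 mM; time 6.0 min

| run | time / min | target / % | starting material / % |
|---|---|---|---|
| Saturday's | 0.250 | 20.1 | 76.8 |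
| Saturday's | 0.667 | 43.6 | 48.2 |
| Saturday's | 1.33 | 65.1 | 20.5 |
| Saturday's | 2.00 | 74.7 | 7.4 |
| Saturday's | 2.50 | 77.7 | 1.8 |
| Saturday's | 3.00 | 78.9 | 1.2 |
| Saturday's | 4.00 | 80.6 | 0 |
| Friday's | 0.250 | 27.5 | 68.8 |
| Friday's | 0.667 | 55.8 | 33.0 |
| Friday's | 1.33 | 73.8 | 7.8 |
| Friday's | 2.00 | 80.0 | 1.0 |
| Friday's | 2.50 | 80.4 | 0.6 |
| Friday's | 3.00 | 80.5 | 0 |
| Friday's | 4.00 | 81.6 | 0 |
| Thursday's | 0.333 | 17.3 | 81.0 |
| Thursday's | 0.667 | 29.5 | 67.2 |
| Thursday's | 1.33 | 41.3 | 51.7 |
| Thursday's | 2.00 | 43.7 | 49.1 |
| Thursday's | 4.00 | 43.2 | 48.4 |

(standard deviation of a reading: 0.5 percentage points)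

- the winner by amount of target, in percent of the starting material charged; "neither" if no more than 2 percentage points parts them (north-west / north-east / neither)
- how much target is there at the end, in percent of the starting material charged: north-west
- how much target is there at the end, in percent of the starting material charged: north-east

- reactions considered so far: starting material + free catalyst -> catalyst intermediate A; reagent + catalyst intermediate A <-> catalyst intermediate B; catalyst intermediate B -> free catalyst + target; target + free catalyst <-> isomer of the product + free catalyst

Each target takes one reagent, so I reckon with the reagent ceiling, the reagent charge as a fraction of the starting-material charge, which for north-east is 35.8%. Below a full charge, reagent is the limiting reagent.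

Saturday's and Friday's runs stand at 110%, above the full charge, so their starting material can go, and it does: 0% remains in each at 4.00 min. Their target reads 80.6% and 81.6%, though the catalyst differs.

But Thursday's ceiling is 51.1%, and 51.6% of its starting material has gone when it stalls. Target there stays flat, 43.7% at 2.00 min and 43.2% at 4.00 min, which is 84.6% of the ceiling.

North-west has Saturday's ratio, a catalyst charge between the two runs, and a longer time, so I expect it near those readings. North-east lies far under its full charge, so target cannot pass 35.8%, and Thursday's share, carried over as an estimate, gives me about 30.3%. I therefore put north-west well ahead.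

The forecast also names north-west, with 81% against 32.3%, and says of Thursday's stall that “free catalyst is trapped as intermediate A, so isomerisation stops”.

The flask gives north-west, with 80.6% against 32.1%, so my estimate for north-east from Thursday's share was too low.

    starting material + free catalyst → catalyst intermediate A (k = 7.40 L mol⁻¹ s⁻¹)
    reagent + catalyst intermediate A ⇌ catalyst intermediate B (K = 8.50 L mol⁻¹, k = 10.0 L mol⁻¹ s⁻¹)
    catalyst intermediate B → free catalyst + target (k = 3.70 s⁻¹)
    target + free catalyst ⇌ isomer of the product + free catalyst, rate k4*[free catalyst]*[target] forward; the back reaction follows from the equilibrium constant (K = 0.240, k = 5.00 L mol⁻¹ s⁻¹)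

At 6.00 min north-east holds 35.8% as target plus isomer, against the ceiling of 35.8%, with reagent at 0% of its own charge. Half of its target-making up to 6.0 min is done by 0.298 min, sooner than the 1.7 min half-life of target toward isomer, forward step alone at 0.292 min.

Take a neighbour of north-east with 0.17 M of reagent: its ceiling is 14.2%, so target cannot pass that. It gives 13.5%, with 85.0% of the starting material left.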